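**Plan**
- Retrosynthesis: cut the benzylic ether bond O11–C11a of ring C first, then cut C4a–O5 and C11a–C11b of ring B together. This leaves a ring A/E aryne and the 3-hydroxy-2-arylpropanoate (tropate ester) of ring D.
- Enabling feature: the adjacent ring A carbons C4a and C11b are flanked unequally, C11b by C1 carrying the ring E oxygen and C4a only by C4–H. The C4a–C11b aryne is therefore a 3-alkoxyaryne that accepts an oxygen nucleophile at C4a and leaves the carbanion at C11b.
- Forward: ring E is built on phloroglucinol (ring A) as a chromanone and reduced to the chroman, and ring A is then armed as the ortho-silyl aryl triflate. Ring D is brought in as the O-benzyl tropate benzyl ester.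
- The aryne annulation closes ring B as a racemic isoflavanone; ring C is closed last by acid.
- Stereochemistry: C6a is set by transfer hydrogenation with dynamic kinetic resolution using RuCl(p-cymene)[(S,S)-TsDPEN], giving the cis-(3S,4S) alcohol. C11a then follows from C6a because ring C can only fuse cis, giving (6aS,11aS).

Key step: step 9

Remark: acid 13 is taken as purchasable. Labels C1–C11b are pterocarpan numbering; locants inside compound names are the chroman numbering of the compound named.

Step 1
Reactants: 1 phloroglucinol; 2 3-methylbut-2-enoic acid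
Product: 3 5,7-dihydroxy-2,2-dimethylchroman-4-one
Conditions: P2O5, MeSO3H, 70 °C
Reagents that add atoms: none
Why: Friedel–Crafts acylation of the threefold-symmetric triol followed by 6-endo oxa-Michael closure of an ortho hydroxyl onto the enone should build ring E on ring A in one operation, and the symmetry of 1 leaves no regiochemical choice.

Step 2
Reactants: 3 5,7-dihydroxy-2,2-dimethylchroman-4-one
Product: 4 5-hydroxy-2,2-dimethyl-4-oxochroman-7-yl N-isopropylcarbamate
Conditions: i-PrNCO (1.05 equiv), Et3N (cat.), CH2Cl2, rt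
Reagents that add atoms: isopropyl isocyanate, CC(C)N=C=O
Why: Base-catalysed carbamoylation of a phenol by an isocyanate is expected only at the 7-OH, because the 5-OH is held in a hydrogen bond to the C4 carbonyl and is far less nucleophilic.

Step 3
Reactants: 4 5-hydroxy-2,2-dimethyl-4-oxochroman-7-yl N-isopropylcarbamate
Product: 5 5-hydroxy-2,2-dimethylchroman-7-yl N-isopropylcarbamate
Conditions: Et3SiH, CF3CO2H, CH2Cl2, rt to 40 °C
Reagents that add atoms: none
Why: Ionic hydrogenation (Kursanov–Parnes reduction) should take the ortho-hydroxyaryl ketone to the methylene through a benzylic cation stabilised by the 5-OH and the ring oxygen, while the aryl carbamate is inert to acid and silane.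

Step 4
Reactants: 5 5-hydroxy-2,2-dimethylchroman-7-yl N-isopropylcarbamate
Product: 6 2,2-dimethyl-5-(triisopropylsilyloxy)chroman-7-yl N-isopropylcarbamate
Conditions: TIPSCl, imidazole, DMF, rt
Reagents that add atoms: triisopropylsilyl chloride, CC(C)[Si](Cl)(C(C)C)C(C)C
Why: Silylation of the now unchelated phenol installs a bulky ether that does not coordinate lithium and screens C6 in the next step.

Step 5
Reactants: 6 2,2-dimethyl-5-(triisopropylsilyloxy)chroman-7-yl N-isopropylcarbamate
Product: 10 2,2-dimethyl-5-(triisopropylsilyloxy)-8-(trimethylsilyl)chroman-7-yl N-isopropylcarbamate, via N-silyl carbamate 7 (not isolated), via aryllithium 8 (not isolated), via disilyl carbamate 9 (not isolated)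
Conditions: TBSOTf, TMEDA, Et2O, 0 °C to rt; n-BuLi, TMEDA, −78 °C; Me3SiCl, −78 °C to rt; aq NaHSO4
Reagents that add atoms: chlorotrimethylsilane, C[Si](C)(C)Cl
Why: Directed ortho-metalation of the carbamate, protected in situ at nitrogen, should occur at C8, which lies between the carbamate and the lithium-coordinating ring oxygen, rather than at C6 beside the non-coordinating OTIPS group; aqueous acid then removes the N-silyl group.

Step 6
Reactants: 10 2,2-dimethyl-5-(triisopropylsilyloxy)-8-(trimethylsilyl)chroman-7-yl N-isopropylcarbamate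
Product: 12 2,2-dimethyl-5-(triisopropylsilyloxy)-8-(trimethylsilyl)chroman-7-yl trifluoromethanesulfonate, via phenol 11 (not isolated)
Conditions: DBU, Et2NH, MeCN, 40 °C; then PhNTf2, rt
Reagents that add atoms: N-phenylbis(trifluoromethanesulfonimide), O=S(=O)(N(c1ccccc1)S(=O)(=O)C(F)(F)F)C(F)(F)F
Why: E1cB cleavage of the N-monoalkyl carbamate (the isocyanate is trapped by Et2NH) followed by sulfonylation of the phenoxide with the mild triflimide should give the ortho-silyl aryl triflate without touching the C–Si or O–Si bonds.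

Step 7
Reactants: 13 (2-hydroxy-4-methoxyphenyl)acetic acid
Product: 14 benzyl [2-(benzyloxy)-4-methoxyphenyl]acetate
Conditions: BnBr (2.3 equiv), K2CO3, DMF, rt
Reagents that add atoms: benzyl bromide, BrCc1ccccc1
Why: Williamson O-alkylation of phenoxide and carboxylate in one operation masks the future O11, which would otherwise compete for the aryne, and makes the ester that later serves as acyl donor.

Step 8
Reactants: 14 benzyl [2-(benzyloxy)-4-methoxyphenyl]acetate
Product: 15 racemic benzyl 2-[2-(benzyloxy)-4-methoxyphenyl]-3-hydroxypropanoate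
Conditions: (CH2O)n (1.05 equiv), K2CO3 (cat.), DMSO, rt
Reagents that add atoms: paraformaldehyde (as formaldehyde), C=O
Why: Aldol-type hydroxymethylation of the arylacetate enolate with formaldehyde is the standard route to tropate esters; one equivalent at room temperature should avoid a second addition and dehydration, and the new centre (future C6a) is racemic and needs no control here.

Step 9
Reactants: 12 2,2-dimethyl-5-(triisopropylsilyloxy)-8-(trimethylsilyl)chroman-7-yl trifluoromethanesulfonate; 15 racemic benzyl 2-[2-(benzyloxy)-4-methoxyphenyl]-3-hydroxypropanoate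
Product: 17 racemic ring E-fused 3-[2-(benzyloxy)-4-methoxyphenyl]-7-(triisopropylsilyloxy)chroman-4-one (isoflavanone; C11a ketone; ring E oxygen on chromanone C5), via aryne 16 (not isolated)
Conditions: KF (3 equiv), 18-crown-6 (3 equiv), THF, 0 °C to rt, 12 added slowly to 15 (1.5 equiv)
Reagents that add atoms: none
Why: Proposed new method: fluoride attacks the trimethylsilyl group of 12 and triflate leaves, giving aryne 16; the hydroxyl oxygen of 15, made nucleophilic by hydrogen bonding to fluoride, adds to C4a, and the aryl anion left at C11b attacks the benzyl ester carbonyl four atoms away (6-exo-trig), expels benzyl oxide and so closes ring B as the chroman-4-one with both C4a–O5 and C11a–C11b formed. The closest known reaction type is the fluoride-induced annulation of arynes with methyl salicylates or anthranilates to xanthones or acridones, in which a heteroatom adds and the neighbouring ester acylates the aryl anion; an aliphatic β-hydroxy ester has not been shown in this role. The regioselectivity needed (O5 to C4a, the carbonyl carbon to C11b) is secured by the ring E oxygen on C1, which distorts the aryne so that the remote carbon C4a is the electrophilic one and stabilises inductively the charge developing at C11b, while the silyloxy group at C3 is one carbon further away and should not override this. The chemoselectivity needed is acylation of the aryl anion ahead of its protonation, favoured by the aprotic solvent, by fluoride holding the hydroxyl proton until benzyl oxide takes it, and by the six-membered transition state; slow release of the aryne at or below room temperature should also limit base-induced dehydration of 15 to the 2-arylacrylate, and the hindered O–Si(i-Pr)3 bond should be attacked far more slowly than the C–SiMe3 bond. No stereocentre is set under control: C6a (chromanone C3) forms racemic and stays epimerisable, which step 11 exploits.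

Step 10
Reactants: 17 racemic O-benzyl O-triisopropylsilyl isoflavanone
Product: 18 racemic ring E-fused 3-(2-hydroxy-4-methoxyphenyl)-7-(triisopropylsilyloxy)chroman-4-one
Conditions: H2 (1 atm), Pd/C, EtOAc, rt
Reagents that add atoms: none
Why: Hydrogenolysis of the aryl benzyl ether frees O11 while the electron-rich aryl ketone, the silyl ether and both pyran rings are inert, and doing it at the ketone stage avoids exposing a labile benzylic alcohol to palladium later.

Step 11
Reactants: 18 racemic ring E-fused 3-(2-hydroxy-4-methoxyphenyl)-7-(triisopropylsilyloxy)chroman-4-one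
Product: 20 (6aS,11aS)-3-O-triisopropylsilyl pterocarpan (the target carrying OSi(i-Pr)3 at C3), via cis-isoflavan-4-ol 19 (not isolated)
Conditions: RuCl(p-cymene)[(S,S)-TsDPEN] (3 mol %), HCO2H/Et3N, EtOAc, 40 °C; then 1 M HCl, rt
Reagents that add atoms: none
Why: Noyori–Ikariya asymmetric transfer hydrogenation with dynamic kinetic resolution, a known route from 2'-hydroxyisoflavanones to pterocarpans, should work because C3–H epimerises under Et3N while the (S,S) catalyst delivers hydride to the carbonyl face that gives 4S and reduces faster the epimer whose aryl group is trans to the incoming hydride, giving cis-(3S,4S) 19 (C6a set by catalyst control); acid then ionises the C11a alcohol to a cation stabilised by three ring A oxygens, and the ring D phenol closes ring C by 5-exo attack, necessarily trans to C6a–H, which fixes C11a as S (substrate control).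

Step 12
Reactants: 20 (6aS,11aS)-3-O-triisopropylsilyl pterocarpan
Product: 21 target (6aS,11aS)-pterocarpan with free C3–OH
Conditions: Bu4NF, AcOH, THF, 0 °C
Reagents that add atoms: none
Why: Fluoride cleavage of the aryl silyl ether under buffered conditions should free the C3 phenol without touching either stereocentre or the benzylic ether of ring C.

**Compound list**
1 | phloroglucinol | Oc1cc(O)cc(O)c1 | starting material
2 | 3-methylbut-2-enoic acid | CC(C)=CC(=O)O | starting material
3 | 5,7-dihydroxy-2,2-dimethylchroman-4-one | CC1(C)CC(=O)c2c(O)cc(O)cc2O1 | intermediate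
4 | 5-hydroxy-2,2-dimethyl-4-oxochroman-7-yl N-isopropylcarbamate | CC(C)NC(=O)Oc1cc(O)c2C(=O)CC(C)(C)Oc2c1 | intermediate
5 | 5-hydroxy-2,2-dimethylchroman-7-yl N-isopropylcarbamate | CC(C)NC(=O)Oc1cc(O)c2CCC(C)(C)Oc2c1 | intermediate
6 | 2,2-dimethyl-5-(triisopropylsilyloxy)chroman-7-yl N-isopropylcarbamate | CC(C)NC(=O)Oc1cc(O[Si](C(C)C)(C(C)C)C(C)C)c2CCC(C)(C)Oc2c1 | intermediate
7 | N-(tert-butyldimethylsilyl) derivative of 6 (not isolated) | CC(C)N(C(=O)Oc1cc(O[Si](C(C)C)(C(C)C)C(C)C)c2CCC(C)(C)Oc2c1)[Si](C)(C)C(C)(C)C | intermediate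
8 | 8-lithio derivative of 7 (not isolated) | CC(C)N(C(=O)Oc1cc(O[Si](C(C)C)(C(C)C)C(C)C)c2CCC(C)(C)Oc2c1[Li])[Si](C)(C)C(C)(C)C | intermediate
9 | 8-trimethylsilyl derivative of 7 (not isolated) | CC(C)N(C(=O)Oc1cc(O[Si](C(C)C)(C(C)C)C(C)C)c2CCC(C)(C)Oc2c1[Si](C)(C)C)[Si](C)(C)C(C)(C)C | intermediate
10 | 2,2-dimethyl-5-(triisopropylsilyloxy)-8-(trimethylsilyl)chroman-7-yl N-isopropylcarbamate | CC(C)NC(=O)Oc1cc(O[Si](C(C)C)(C(C)C)C(C)C)c2CCC(C)(C)Oc2c1[Si](C)(C)C | intermediate
11 | 2,2-dimethyl-5-(triisopropylsilyloxy)-8-(trimethylsilyl)chroman-7-ol (not isolated) | CC1(C)CCc2c(O[Si](C(C)C)(C(C)C)C(C)C)cc(O)c([Si](C)(C)C)c2O1 | intermediate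
12 | 2,2-dimethyl-5-(triisopropylsilyloxy)-8-(trimethylsilyl)chroman-7-yl trifluoromethanesulfonate (ring A/E aryne precursor) | CC1(C)CCc2c(O[Si](C(C)C)(C(C)C)C(C)C)cc(OS(=O)(=O)C(F)(F)F)c([Si](C)(C)C)c2O1 | intermediate
13 | (2-hydroxy-4-methoxyphenyl)acetic acid | COc1ccc(CC(=O)O)c(O)c1 | starting material
14 | benzyl [2-(benzyloxy)-4-methoxyphenyl]acetate | COc1ccc(CC(=O)OCc2ccccc2)c(OCc2ccccc2)c1 | intermediate
15 | racemic benzyl 2-[2-(benzyloxy)-4-methoxyphenyl]-3-hydroxypropanoate (ring D tropate ester) | COc1ccc(C(CO)C(=O)OCc2ccccc2)c(OCc2ccccc2)c1 | intermediate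
16 | 2,2-dimethyl-5-(triisopropylsilyloxy)-7,8-didehydrochroman (C4a–C11b aryne, not isolated) | CC1(C)CCC2=C(O1)C#CC=C2O[Si](C(C)C)(C(C)C)C(C)C | intermediate
17 | racemic 3-[2-(benzyloxy)-4-methoxyphenyl]-7-(triisopropylsilyloxy)chroman-4-one with ring E (2,2-dimethyldihydropyran) fused across C5–C6, oxygen on C5 | COc1ccc(c(OCc2ccccc2)c1)C1COc2cc(O[Si](C(C)C)(C(C)C)C(C)C)c3CCC(C)(C)Oc3c2C1=O | intermediate
18 | racemic 3-(2-hydroxy-4-methoxyphenyl) analogue of 17 | COc1ccc(c(O)c1)C1COc2cc(O[Si](C(C)C)(C(C)C)C(C)C)c3CCC(C)(C)Oc3c2C1=O | intermediate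
19 | (3S,4S)-cis-3-(2-hydroxy-4-methoxyphenyl)-7-(triisopropylsilyloxy)chroman-4-ol with ring E fused across C5–C6 (not isolated) | O[C@@H]1c2c(cc(O[Si](C(C)C)(C(C)C)C(C)C)c3c2OC(C)(C)CC3)OC[C@@H]1c1ccc(OC)cc1O | intermediate
20 | (6aS,11aS)-3-O-triisopropylsilyl pterocarpan | COc1ccc2c(c1)O[C@@H]1c3c(cc(O[Si](C(C)C)(C(C)C)C(C)C)c4c3OC(C)(C)CC4)OC[C@H]21 | intermediate
21 | (6aS,11aS)-pterocarpan with C3–OH, C9–OMe and the 2,2-dimethyldihydropyran ring E on C1 (O)/C2 | COc1ccc2c(c1)O[C@@H]1c3c(cc(O)c4c3OC(C)(C)CC4)OC[C@H]21 | target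

**Step count**
Total: 12 steps. Longest linear sequence: 10 steps (1 to 21 through steps 1–6 and 9–12); the ring D branch is 2 steps (7, 8).

**Steps most likely to fail**

1. Step 9 (new method). The aryl anion may be protonated before it acylates, giving plain O-arylation of 15. The hydroxy ester may also lose water under fluoride, and fluoride may strip the silyl ether. The fallback sets out from 14 and 12 and returns at 17. α-Methylenation of 14 ((CH2O)n, K2CO3, Bu4NI, toluene, 80 °C) should give benzyl 2-[2-(benzyloxy)-4-methoxyphenyl]acrylate F1. LiOH in THF/water then gives 2-[2-(benzyloxy)-4-methoxyphenyl]acrylic acid F2. F2 and 12 with CsF in THF at about 100 °C should undergo the known insertion of an aryne into the C–O bond of a carboxylic acid: the carboxylate oxygen adds to C4a, and the acyl carbon goes to C11b through a four-membered adduct that opens. This gives the ortho-hydroxyaryl vinyl ketone 2-[2-(benzyloxy)-4-methoxyphenyl]-1-[7-hydroxy-2,2-dimethyl-5-(triisopropylsilyloxy)chroman-8-yl]prop-2-en-1-one F3, whose phenoxide closes ring B by 6-endo-trig oxa-Michael addition to give 17. The two aryne bonds and their regiochemistry are unchanged, and neither an aliphatic alkoxide nor a base-sensitive hydroxy ester is involved.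

2. Step 11. Hydride transfer to a ketone that is electron-rich and flanked by the ring E oxygen may be slow, or epimerisation at C3 may not keep pace with reduction; either would erode conversion, cis selectivity or enantiopurity. The fallback sets out from 17 and returns at 20, setting C6a by alkene hydrogenation instead.
   - NaBH4 in MeOH/THF should give the ring E-fused 3-[2-(benzyloxy)-4-methoxyphenyl]-7-(triisopropylsilyloxy)chroman-4-ol F4 as a mixture of racemic diastereomers.
   - TsOH (cat.) in toluene at 80 °C dehydrates it to the 3-aryl-2H-chromene (isoflav-3-ene) F5.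
   - Asymmetric hydrogenation with [Ir(cod)(tBu-PHOX)][B(C6H3(CF3)2)4], using the ligand enantiomer that delivers the 3S product (H2, CH2Cl2), should give the (3S)-isoflavan F6.
   - H2, Pd/C removes the benzyl group to give the (3S)-2'-hydroxyisoflavan F7.
   - DDQ abstracts hydride from C11a (para to the silyloxy group), and the ring D phenol traps the cation trans to C6a–H, giving 20. This oxidative closure of 2'-hydroxyisoflavans to pterocarpans is known.

3. Step 5. Lithiation may occur at the wrong ortho position (C6), or the carbamoyl group may migrate to carbon (anionic ortho-Fries). The fallback sets out from 6 and returns at 12.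
   - DBU/Et2NH in MeCN cleaves the carbamate to 2,2-dimethyl-5-(triisopropylsilyloxy)chroman-7-ol F8.
   - NBS in CH2Cl2 at −78 °C should brominate ortho to the free hydroxyl at C8, C6 being screened by the silyl ether, giving 8-bromo-2,2-dimethyl-5-(triisopropylsilyloxy)chroman-7-ol F9.
   - (Me3Si)2NH gives the trimethylsilyl ether [8-bromo-2,2-dimethyl-5-(triisopropylsilyloxy)chroman-7-yl]oxytrimethylsilane F10.
   - n-BuLi at −78 °C effects bromine–lithium exchange and a retro-Brook shift of silicon from oxygen to C8, giving the lithium phenoxide of 11, lithium 2,2-dimethyl-5-(triisopropylsilyloxy)-8-(trimethylsilyl)chroman-7-olate F11, which Tf2O converts into 12.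

**Further compounds**
F1 | step 9 | benzyl 2-[2-(benzyloxy)-4-methoxyphenyl]acrylate | COc1ccc(C(=C)C(=O)OCc2ccccc2)c(OCc2ccccc2)c1
F2 | step 9 | 2-[2-(benzyloxy)-4-methoxyphenyl]acrylic acid | COc1ccc(C(=C)C(=O)O)c(OCc2ccccc2)c1
F3 | step 9 | 2-[2-(benzyloxy)-4-methoxyphenyl]-1-[7-hydroxy-2,2-dimethyl-5-(triisopropylsilyloxy)chroman-8-yl]prop-2-en-1-one | CC1(C)CCc2c(O[Si](C(C)C)(C(C)C)C(C)C)cc(O)c(C(=O)C(=C)c3ccc(OC)cc3OCc3ccccc3)c2O1
F4 | step 11 | ring E-fused 3-[2-(benzyloxy)-4-methoxyphenyl]-7-(triisopropylsilyloxy)chroman-4-ol (racemic diastereomer mixture) | COc1ccc(c(OCc2ccccc2)c1)C1COc2cc(O[Si](C(C)C)(C(C)C)C(C)C)c3CCC(C)(C)Oc3c2C1O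
F5 | step 11 | ring E-fused 3-[2-(benzyloxy)-4-methoxyphenyl]-7-(triisopropylsilyloxy)-2H-chromene (isoflav-3-ene) | COc1ccc(c(OCc2ccccc2)c1)C1=Cc2c3OC(C)(C)CCc3c(O[Si](C(C)C)(C(C)C)C(C)C)cc2OC1
F6 | step 11 | ring E-fused (3S)-3-[2-(benzyloxy)-4-methoxyphenyl]-7-(triisopropylsilyloxy)chroman (isoflavan) | COc1ccc(c(OCc2ccccc2)c1)[C@@H]1Cc2c3OC(C)(C)CCc3c(O[Si](C(C)C)(C(C)C)C(C)C)cc2OC1
F7 | step 11 | ring E-fused (3S)-3-(2-hydroxy-4-methoxyphenyl)-7-(triisopropylsilyloxy)chroman | COc1ccc(c(O)c1)[C@@H]1Cc2c3OC(C)(C)CCc3c(O[Si](C(C)C)(C(C)C)C(C)C)cc2OC1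
F8 | step 5 | 2,2-dimethyl-5-(triisopropylsilyloxy)chroman-7-ol | CC1(C)CCc2c(O[Si](C(C)C)(C(C)C)C(C)C)cc(O)cc2O1
F9 | step 5 | 8-bromo-2,2-dimethyl-5-(triisopropylsilyloxy)chroman-7-ol | CC1(C)CCc2c(O[Si](C(C)C)(C(C)C)C(C)C)cc(O)c(Br)c2O1
F10 | step 5 | [8-bromo-2,2-dimethyl-5-(triisopropylsilyloxy)chroman-7-yl]oxytrimethylsilane | CC1(C)CCc2c(O[Si](C(C)C)(C(C)C)C(C)C)cc(O[Si](C)(C)C)c(Br)c2O1
F11 | step 5 | lithium 2,2-dimethyl-5-(triisopropylsilyloxy)-8-(trimethylsilyl)chroman-7-olate | CC1(C)CCc2c(O[Si](C(C)C)(C(C)C)C(C)C)cc([O-])c([Si](C)(C)C)c2O1.[Li+]
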